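You asked what going from 90 °C up to 105 °C does over the same 20 h, so here is my quick number against your hunch, starting from the two flasks as they stand:

- dusk: Ty 0.43 M; Ly 61 mM (held); Jy 8.60 mM; temperature 105 °C; time 20 h
- autumn: Ty 0.43 M; Ly 61 mM (held); Jy 8.60 mM; temperature 90 °C; time 20 h

    Qe + Gu → Qa (k1 = 1.9 M⁻¹ h⁻¹, Ea1 = 88.0 kJ mol⁻¹)
    Ty + Qe → Qi (k2 = 0.76 M⁻¹ h⁻¹, Ea2 = 69.0 kJ mol⁻¹)
    Ly ⇌ Qe, rate k3*(csat - [Qe]) (k3 = 0.95 h⁻¹, csat = 61 mM)
    Qi + Jy → Dz (k4 = 0.12 M⁻¹ h⁻¹, Ea4 = 84.0 kJ mol⁻¹)
    Qe + Qi → Gu (k5 = 0.036 M⁻¹ h⁻¹, Ea5 = 102 kJ mol⁻¹)
    (constants at 90 °C)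

- at the start none of Qe is dissolved
- the list of constants is for 90 °C, to be carried to other temperatures by the activation energies

1. the flask with the highest share of Qa in all that became Qa or Dz ("all alike" if they lie within 1.5 percentage points) (dusk / autumn / all alike)
2. share of Qa in all that became Qa or Dz, dusk
3. share of Qa in all that became Qa or Dz, autumn

- I freeze [Qe] first: Ly feeds it and Ty consumes it, and balancing the two at the start of autumn gives 45.4 mM, less than the ceiling of 61 mM, so in autumn Ty holds [Qe] below that ceiling, and for a quick number I still freeze [Qe] at the ceiling, knowing that this is an upper figure and not what the flask will hold.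
- Qi then has two exits, towards Gu and towards Dz, and [Qi] cancels when you divide one rate by the other, which leaves the number I would carry to any such flask: S, a selectivity factor, the constant of Qe + Qi times [Qe] over the constant of Qi + Jy times [Jy].
- With [Jy] held at its charge, S comes to 2.13 in autumn and 2.70 in dusk, the higher value coming from the Gu-forming step speeding up 3.8 times while the Dz-forming step speeds up 3.0 times.
- Gu is not yet Qa, though, since a Gu waits about τ, one over the constant of Qe + Gu times [Qe], which is 8.63 h in autumn and 2.72 h in dusk.
- If Qi climbs roughly in a straight line, what has passed into Gu grows with the square of time, so the part already at Qa, f, is the square of one minus τ over the time: 0.323 in autumn and 0.747 in dusk.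
- The share of Qa is then fS over one plus fS, so I commit to 66.8% in dusk and 40.8% in autumn, 26 percentage points apart against a margin of 1.5 points.
- Your forecast also says dusk, with 70% and 45%, each a little higher than mine , on the ground that “the high activation energies of steps 5 and 1 speed the route to Qa more than step 4 speeds Dz”.

The simulation puts dusk ahead, at 70.3% against 45.1% in autumn. In autumn at 20.0 h, Qe is made 1.03 times as fast as it is used, net, with [Qe] at 0.0514 M, and Qa plus Gu stand to Dz at 1.96, where S was 2.13. In the neighbouring flask that is autumn with 0.021 M of Jy, S becomes 0.871 and the same f gives a share of 22.0%, while that flask itself stands at 25.1%.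

(Its constants come from no measurement.)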